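**Plan**
Retrosynthesis: cut C8–C17 (hydroxymethyl anion onto a C8 ketone), C12–C13 (B-alkyl Suzuki–Miyaura), one C4–CH3, then ring A at C1–C2 and C4–C5, then C10–C1 and C9–C11 on a cyclohexenone.
Forward: ring B comes from a 1,4-cyclohexanedione monoketal; conjugate addition/aldol puts vinyl on C9 and C1 on C10; ring A is closed onto ring B by a [3+3] double aldol condensation with butan-2-one; ring A is then reduced and methylated; side chain and C17 are joined last.
Enabling feature: C3 carries the oxygen between C2 and C4 (a ketone with two enolisable α-carbons), and C1 and C5 both sit on the quaternary C10 of ring B, so a C1 aldehyde/C5 ketone pair is a non-enolisable 1,3-dielectrophile whose double condensation product cannot aromatise.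
Stereochemistry: C9/C10 from a copper-catalysed asymmetric conjugate addition with anti enolate trapping; C5 and quaternary C4 from dissolving-metal reductive methylation of the ring A enone; C3 from axial hydride delivery; C8 from equatorial Grignard attack; 13Z from a Z vinyl iodide.

Key step: step 4

Remark: bicyclic compounds are numbered as labdanes (ring A = C1–C5 and C10, ring B = C5–C10, C20 on C10, C17 on C8, chain C11–C16); compound 1, methyl but-2-ynoate and the organometallic reagents are taken as purchasable.

Step 1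
Reactants: 1 7-methyl-1,4-dioxaspiro[4.5]decan-8-one
Product: 3 7-methyl-1,4-dioxaspiro[4.5]dec-6-en-8-one, via silyl enol ether 2 (not isolated)
Conditions: Me3SiCl, NaI, Et3N, MeCN, rt; then Pd(OAc)2 (cat.), O2 (1 atm), DMSO, 50 °C
Reagents that add atoms: none
Why: Saegusa–Ito dehydrogenation, in which the more substituted (thermodynamic) silyl enol ether is palladated and β-hydride elimination towards the ring CH2 gives the 2-methyl enone, the racemic centre of 1 being destroyed.

Step 2
Reactants: 3 7-methyl-1,4-dioxaspiro[4.5]dec-6-en-8-one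
Product: 5 (6S,7R)-6-ethenyl-7-(hydroxymethyl)-7-methyl-1,4-dioxaspiro[4.5]decan-8-one, via magnesium enolate 4 (not isolated)
Conditions: vinylmagnesium bromide, CuBr·SMe2 (cat.), 1-[2-(diphenylphosphino)ferrocenyl]ethyldicyclohexylphosphine (Josiphos, cat.; ligand enantiomer to be fixed in a test run for the 6S adduct), t-BuOMe, −78 °C; then CH2O (gas, from cracked paraformaldehyde), −78 → −40 °C; aqueous work-up
Reagents that add atoms: vinylmagnesium bromide C=C[Mg]Br; formaldehyde C=O
Why: Copper-catalysed asymmetric conjugate addition followed by aldol trapping, in which the chiral copper–diphosphine complex selects the enone face at C9 and formaldehyde then enters the tetrasubstituted enolate anti to the new vinyl group, so that the hydroxymethyl group (future C1) is trans to vinyl at the quaternary C10.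

Step 3
Reactants: 5 (6S,7R)-6-ethenyl-7-(hydroxymethyl)-7-methyl-1,4-dioxaspiro[4.5]decan-8-one
Product: 6 (6S,7R)-6-ethenyl-7-methyl-8-oxo-1,4-dioxaspiro[4.5]decane-7-carbaldehyde
Conditions: 1,1,1-triacetoxy-1,1-dihydro-1,2-benziodoxol-3(1H)-one, CH2Cl2, 0 °C → rt
Reagents that add atoms: none
Why: Periodinane oxidation of the neopentyl primary alcohol should give the non-enolisable 2-formyl ketone under neutral conditions that leave the ketal, the vinyl group and the quaternary C10 untouched.

Step 4
Reactants: 6 (6S,7R)-6-ethenyl-7-methyl-8-oxo-1,4-dioxaspiro[4.5]decane-7-carbaldehyde; 7 butan-2-one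
Product: 9 (9S,10S)-8,8-(ethylenedioxy)-13,14,15,16,17,19-hexanorlabda-1,4,11-trien-3-one, via aldol adduct 8 (not isolated)
Conditions: butan-2-one (excess, as solvent), piperidine (cat.), AcOH (cat.), 4 Å molecular sieves, 80 °C
Reagents that add atoms: none
Why: Secondary-amine/acid-catalysed double aldol condensation ([3+3] cyclocondensation): the iminium ion of the C1 aldehyde is attacked by the methyl-side enamine of butan-2-one (C1–C2), the methylene carbon of the same ketone then closes onto the C5 ketone (C4–C5), and two dehydrations give the cross-conjugated dienone. The closest known reaction type is the condensation of 2-formyl-2-alkylcycloalkanones with acetone to 4,4-disubstituted cyclohexa-2,5-dienones. Ring A closes in a 6-(enolendo)-exo-trig aldol step while C1 is still tetrahedral (aldol adduct 8 or its amine adduct), and reversible amine conjugate addition keeps an early-formed E enone from blocking the closure. No stereocenter is created: C1, C2, C4 and C5 are trigonal in 9, C9 and C10 are untouched, and C5, C4 and C3 are set afterwards from this dienone. The step needs chemoselectivity (aldehyde before ketone, secured by the far more electrophilic formyl group) and regioselectivity within butan-2-one (methyl carbon to C1, methylene carbon to C5), secured by the neopentyl-type aldehyde on quaternary C10 accepting only the unhindered methyl-side enamine, after which the ring can close only through the methylene carbon. Because C10 is quaternary the dienone cannot aromatise, and conjugation makes the double dehydration the thermodynamic sink.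

Step 5
Reactants: 9 (9S,10S)-8,8-(ethylenedioxy)-13,14,15,16,17,19-hexanorlabda-1,4,11-trien-3-one
Product: 10 (9S,10S)-8,8-(ethylenedioxy)-13,14,15,16,17,19-hexanorlabda-4,11-dien-3-one
Conditions: Cu(OAc)2·H2O (cat.), 1,2-bis(diphenylphosphino)benzene (cat.), (EtO)2MeSiH, t-BuOH, toluene, rt
Reagents that add atoms: none
Why: Copper hydride 1,4-reduction, in which hydride adds to the less substituted enone carbon C1 and not to the fully substituted C5, the isolated vinyl group is inert, and protonation at C2 leaves the 4-methyl C4=C5 enone.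

Step 6
Reactants: 10 (9S,10S)-8,8-(ethylenedioxy)-13,14,15,16,17,19-hexanorlabda-4,11-dien-3-one
Product: 12 (5S,9S,10R)-8,8-(ethylenedioxy)-13,14,15,16,17-pentanorlabd-11-en-3-one, via lithium enolate 11 (not isolated)
Conditions: Li, NH3/THF, t-BuOH (1 equiv), −78 °C; then MeI, −78 → −33 °C
Reagents that add atoms: iodomethane CI
Why: Birch-type reductive alkylation, in which axial protonation at C5 of the reduced enone gives the trans ring fusion (H5 anti to the C10 methyl) and the regiospecific C3–C4 lithium enolate is C-methylated at C4 to complete the gem-dimethyl quaternary carbon.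

Step 7
Reactants: 12 (5S,9S,10R)-8,8-(ethylenedioxy)-13,14,15,16,17-pentanorlabd-11-en-3-one
Product: 13 (3R,5S,9S,10R)-8,8-(ethylenedioxy)-13,14,15,16,17-pentanorlabd-11-en-3-ol
Conditions: NaBH4, MeOH, 0 °C
Reagents that add atoms: none
Why: Hydride reduction, in which NaBH4 attacks C3 axially from the face opposite the axial methyl groups on C4 and C10 and so gives the equatorial alcohol, cis to the C10 methyl.

Step 8
Reactants: 14 methyl but-2-ynoate
Product: 15 methyl (2Z)-3-iodobut-2-enoate
Conditions: NaI, AcOH, 115 °C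
Reagents that add atoms: sodium iodide [Na+].[I-]
Why: Hydroiodination of the ynoate by iodide conjugate addition and anti protonation should give the Z β-iodo enoate with iodine cis to the ester.

Step 9
Reactants: 13 (3R,5S,9S,10R)-8,8-(ethylenedioxy)-13,14,15,16,17-pentanorlabd-11-en-3-ol; 15 methyl (2Z)-3-iodobut-2-enoate
Product: 17 methyl (3R,5S,9S,10R,13Z)-8,8-(ethylenedioxy)-3-hydroxy-17-norlabd-13-en-15-oate, via B-alkyl borane 16 (not isolated)
Conditions: 9-BBN, THF, rt; then 15, [PdCl2(dppf)] (cat.), AsPh3 (cat.), Cs2CO3, DMF/H2O, rt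
Reagents that add atoms: none
Why: Hydroboration/B-alkyl Suzuki–Miyaura coupling, in which 9-BBN places boron on the terminal vinyl carbon (C12) and the alkylborane couples with the vinyl iodide with retention, so the C12 chain ends up cis to the ester (13Z).

Step 10
Reactants: 17 methyl (3R,5S,9S,10R,13Z)-8,8-(ethylenedioxy)-3-hydroxy-17-norlabd-13-en-15-oate
Product: 19 (3R,5S,9S,10R,13Z)-3-hydroxy-8-oxo-17-norlabd-13-en-15-oic acid, via lithium carboxylate 18 (not isolated)
Conditions: LiOH, THF/MeOH/H2O, 45 °C; then 2 M HCl (to pH 1), rt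
Reagents that add atoms: lithium hydroxide [Li+].[OH-]; water O
Why: Ester saponification followed by acid-catalysed ketal hydrolysis in the same flask should free the acid and the C8 ketone, C9 (now α to the ketone) already carrying its side chain in the thermodynamically preferred equatorial position.

Step 11
Reactants: 19 (3R,5S,9S,10R,13Z)-3-hydroxy-8-oxo-17-norlabd-13-en-15-oic acid
Product: 20 (3R,5S,8R,9S,10R,13Z)-3,8-dihydroxy-17-[dimethyl(propan-2-yloxy)silyl]labd-13-en-15-oic acid
Conditions: [dimethyl(propan-2-yloxy)silyl]methylmagnesium chloride (excess, made from (chloromethyl)dimethyl(propan-2-yloxy)silane and Mg), THF, 0 °C → rt; aqueous work-up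
Reagents that add atoms: [dimethyl(propan-2-yloxy)silyl]methylmagnesium chloride CC(C)O[Si](C)(C)C[Mg]Cl
Why: Grignard addition of a hydroxymethyl anion equivalent, in which the bulky reagent attacks the C8 ketone along the equatorial trajectory because the axial one is blocked by the syn-axial C10 methyl, giving the axial C8 hydroxyl (cis to the C10 methyl) and equatorial C17.

Step 12
Reactants: 20 (3R,5S,8R,9S,10R,13Z)-3,8-dihydroxy-17-[dimethyl(propan-2-yloxy)silyl]labd-13-en-15-oic acid
Product: 21 (3R,5S,8R,9S,10R,13Z)-3,8,17-trihydroxylabd-13-en-15-oic acid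
Conditions: H2O2 (30% aq.), KF, KHCO3, THF/MeOH, rt
Reagents that add atoms: hydrogen peroxide OO
Why: Tamao–Fleming oxidation should convert the C17–Si bond of the alkoxysilane into C17–OH without touching the electron-poor C13=C14 double bond or the C8 stereocenter.

Step 13
Reactants: 21 (3R,5S,8R,9S,10R,13Z)-3,8,17-trihydroxylabd-13-en-15-oic acid
Product: 22 (3R,5S,8R,9S,10R,13Z)-3,8-dihydroxy-17-oxolabd-13-en-15-oic acid
Conditions: TEMPO (cat.), PhI(OAc)2, CH2Cl2, rt
Reagents that add atoms: none
Why: TEMPO-catalysed oxidation with PhI(OAc)2 is selective for the primary C17 alcohol over the hindered secondary C3 and tertiary C8 alcohols and should stop at the aldehyde under anhydrous conditions.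

**Compound list**
1 | 7-methyl-1,4-dioxaspiro[4.5]decan-8-one (racemic) | CC1CC2(CCC1=O)OCCO2 | starting material
2 | trimethyl[(7-methyl-1,4-dioxaspiro[4.5]dec-7-en-8-yl)oxy]silane | CC1=C(O[Si](C)(C)C)CCC2(C1)OCCO2 | intermediate
3 | 7-methyl-1,4-dioxaspiro[4.5]dec-6-en-8-one | CC1=CC2(CCC1=O)OCCO2 | intermediate
4 | bromomagnesium (6S)-6-ethenyl-7-methyl-1,4-dioxaspiro[4.5]dec-7-en-8-olate | C=C[C@H]1C(C)=C(O[Mg]Br)CCC12OCCO2 | intermediate
5 | (6S,7R)-6-ethenyl-7-(hydroxymethyl)-7-methyl-1,4-dioxaspiro[4.5]decan-8-one | C=C[C@H]1[C@](C)(CO)C(=O)CCC12OCCO2 | intermediate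
6 | (6S,7R)-6-ethenyl-7-methyl-8-oxo-1,4-dioxaspiro[4.5]decane-7-carbaldehyde | C=C[C@H]1[C@](C)(C=O)C(=O)CCC12OCCO2 | intermediate
7 | butan-2-one | CCC(C)=O | starting material
8 | (6S,7R)-6-ethenyl-7-(1-hydroxy-3-oxopentyl)-7-methyl-1,4-dioxaspiro[4.5]decan-8-one (carbinol carbon not defined) | C=C[C@H]1[C@](C)(C(O)CC(=O)CC)C(=O)CCC12OCCO2 | intermediate
9 | (9S,10S)-8,8-(ethylenedioxy)-13,14,15,16,17,19-hexanorlabda-1,4,11-trien-3-one (ring A cross-conjugated dienone, 9-vinyl, 8-dioxolane) | C=C[C@H]1[C@]2(C)C=CC(=O)C(C)=C2CCC13OCCO3 | intermediate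
10 | (9S,10S)-8,8-(ethylenedioxy)-13,14,15,16,17,19-hexanorlabda-4,11-dien-3-one | C=C[C@H]1[C@]2(C)CCC(=O)C(C)=C2CCC13OCCO3 | intermediate
11 | lithium (5S,9S,10R)-8,8-(ethylenedioxy)-13,14,15,16,17,19-hexanorlabda-3,11-dien-3-olate | C=C[C@H]1[C@]2(C)CCC(O[Li])=C(C)[C@H]2CCC13OCCO3 | intermediate
12 | (5S,9S,10R)-8,8-(ethylenedioxy)-13,14,15,16,17-pentanorlabd-11-en-3-one | C=C[C@H]1[C@]2(C)CCC(=O)C(C)(C)[C@H]2CCC13OCCO3 | intermediate
13 | (3R,5S,9S,10R)-8,8-(ethylenedioxy)-13,14,15,16,17-pentanorlabd-11-en-3-ol | C=C[C@H]1[C@]2(C)CC[C@@H](O)C(C)(C)[C@H]2CCC13OCCO3 | intermediate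
14 | methyl but-2-ynoate | CC#CC(=O)OC | starting material
15 | methyl (2Z)-3-iodobut-2-enoate | C/C(I)=C/C(=O)OC | intermediate
16 | 9-[(3R,5S,9S,10R)-8,8-(ethylenedioxy)-3-hydroxy-13,14,15,16,17-pentanorlabdan-12-yl]-9-borabicyclo[3.3.1]nonane | B1(CC[C@H]2[C@]3(C)CC[C@@H](O)C(C)(C)[C@H]3CCC24OCCO4)C5CCCC1CCC5 | intermediate
17 | methyl (3R,5S,9S,10R,13Z)-8,8-(ethylenedioxy)-3-hydroxy-17-norlabd-13-en-15-oate | C/C(=C/C(=O)OC)CC[C@H]1[C@]2(C)CC[C@@H](O)C(C)(C)[C@H]2CCC13OCCO3 | intermediate
18 | lithium (3R,5S,9S,10R,13Z)-8,8-(ethylenedioxy)-3-hydroxy-17-norlabd-13-en-15-oate | C/C(=C/C(=O)[O-])CC[C@H]1[C@]2(C)CC[C@@H](O)C(C)(C)[C@H]2CCC13OCCO3.[Li+] | intermediate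
19 | (3R,5S,9S,10R,13Z)-3-hydroxy-8-oxo-17-norlabd-13-en-15-oic acid | C/C(=C/C(=O)O)CC[C@H]1[C@]2(C)CC[C@@H](O)C(C)(C)[C@H]2CCC1=O | intermediate
20 | (3R,5S,8R,9S,10R,13Z)-3,8-dihydroxy-17-[dimethyl(propan-2-yloxy)silyl]labd-13-en-15-oic acid | C/C(=C/C(=O)O)CC[C@H]1[C@]2(C)CC[C@@H](O)C(C)(C)[C@H]2CC[C@]1(O)C[Si](C)(C)OC(C)C | intermediate
21 | (3R,5S,8R,9S,10R,13Z)-3,8,17-trihydroxylabd-13-en-15-oic acid | C/C(=C/C(=O)O)CC[C@H]1[C@]2(C)CC[C@@H](O)C(C)(C)[C@H]2CC[C@]1(O)CO | intermediate
22 | (3R,5S,8R,9S,10R,13Z)-3,8-dihydroxy-17-oxolabd-13-en-15-oic acid | C/C(=C/C(=O)O)CC[C@H]1[C@]2(C)CC[C@@H](O)C(C)(C)[C@H]2CC[C@]1(O)C=O | target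

**Summary**
Total step count: 13. Longest linear sequence: 12 steps (steps 1–7 and 9–13); step 8 is a one-step side branch.

The three steps most likely to fail, each with one fallback:

Step 2. The copper catalyst may not discriminate the enone faces well enough with a vinyl Grignard reagent on this α-methyl, γ-ketal enone. 1,2-Addition may compete, and capture of the hindered enolate by formaldehyde may be reversible or incomplete. The fallback sets out from 3: the same addition/aldol sequence run without chiral ligand (vinylmagnesium bromide, CuBr·SMe2, then CH2O) should give the racemic hydroxymethyl ketone F1. Kinetic resolution by lipase-catalysed acetylation (Burkholderia cepacia lipase, vinyl acetate, t-BuOMe; enzyme screened so that the 6R,7S enantiomer reacts) removes the unwanted enantiomer as the acetate F2. The unreacted (6S,7R) alcohol is 5, where the route is rejoined.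

Step 4. The methylene carbon of butan-2-one may attack the aldehyde in place of the methyl carbon (wrong regioisomer), the amine may strip the formyl group from the 2-formyl ketone, or the sequence may stall at the open-chain enone. The fallback sets out from 6: Knoevenagel condensation with methyl 3-oxopentanoate (piperidine, AcOH) fixes the doubly activated methylene as C2, and closure of the γ-methylene onto C5 should give the ester dienone F3. Copper hydride 1,4-reduction of the doubly activated C1=C2 bond (conditions of step 5) gives the β-keto ester F4. Krapcho dealkoxycarbonylation (LiCl, wet DMSO, 140 °C) then gives 10, where the route is rejoined; step 5 is not needed.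

Step 11. The basic Grignard reagent, also consumed by the acid and alcohol protons, may enolise the hindered C8 ketone instead of adding, and some axial attack may erode the C8 configuration. The fallback sets out from 19: Corey–Chaykovsky reaction with dimethylsulfoxonium methylide (trimethylsulfoxonium iodide, NaH, DMSO, excess) adds reversibly and places the new CH2 equatorial, which should give the spiro-epoxide F5. Opening at the primary carbon with aqueous NaOH in DMSO (80 °C) gives 21, where the route is rejoined; step 12 is not needed.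

**Further compounds**
F1 | step 2 | racemic 6-ethenyl-7-(hydroxymethyl)-7-methyl-1,4-dioxaspiro[4.5]decan-8-one (6S,7R and 6R,7S, vinyl trans to hydroxymethyl) | C=C[C@H]1[C@](C)(CO)C(=O)CCC12OCCO2.C=C[C@@H]1[C@@](C)(CO)C(=O)CCC12OCCO2
F2 | step 2 | [(6R,7S)-6-ethenyl-7-methyl-8-oxo-1,4-dioxaspiro[4.5]decan-7-yl]methyl acetate | C=C[C@@H]1[C@@](C)(COC(C)=O)C(=O)CCC12OCCO2
F3 | step 4 | methyl (9S,10S)-8,8-(ethylenedioxy)-3-oxo-13,14,15,16,17,19-hexanorlabda-1,4,11-triene-2-carboxylate | C=C[C@H]1[C@]2(C)C=C(C(=O)OC)C(=O)C(C)=C2CCC13OCCO3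
F4 | step 4 | methyl (9S,10S)-8,8-(ethylenedioxy)-3-oxo-13,14,15,16,17,19-hexanorlabda-4,11-diene-2-carboxylate (C2 not defined) | C=C[C@H]1[C@]2(C)CC(C(=O)OC)C(=O)C(C)=C2CCC13OCCO3
F5 | step 11 | (3R,5S,8R,9S,10R,13Z)-8,17-epoxy-3-hydroxylabd-13-en-15-oic acid | C/C(=C/C(=O)O)CC[C@H]1[C@]2(C)CC[C@@H](O)C(C)(C)[C@H]2CC[C@]13CO3
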